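Target: (3R,5S)-1-(4-hydroxy-3-methoxyphenyl)tetradecane-3,5-diol, an open-chain syn-1,3-diol whose only permanent ring is the arene.
Cuts, in retrosynthetic order: C1–H back to C1–OH; C3–O back to C3–Si; aryl–C1 (aryl Grignard plus aldehyde); C1–C2 and C3–Si together (alkene, tethered Si–H and CO); O5–Si; C4–C5 (allyl plus decanal).
Enabling feature: O3 and O5 stand 1,3 and C1 lies two carbons beyond C3. A C5 homoallylic alcohol with a C2=C3 alkene can therefore take a silicon hung on O5 at C3 (masked O3) and CO at C2 (future C1), through the ring O5–Si–C3–C4–C5.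
Forward order: allylboration builds C2–C14, the silyl tether is attached, the temporary 1,2-oxasilolane closes with one-carbon extension, C1 is arylated, silicon is excised oxidatively (ring opened), and hydrogenolysis finishes.
Stereochemistry: C5 comes from the chiral phosphoric acid catalyst of the allylboration. C3 comes from 1,3-induction by C5 in the ring closure and retention in the C–Si oxidation. The C1 carbinol centre is transient.

Key step: step 3

Remark: locants C1–C14 are those of the tetradecane chain of the target (C1 benzylic). The CIP letter at C3 changes between intermediates only because substituent ranks change; the spatial arrangement stays the same.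

Step 1
Reactants: 1 decanal; 2 allylboronic acid pinacol ester
Product: 4 (S)-tridec-1-en-4-ol, via homoallylic pinacol borate 3 (not isolated)
Conditions: (R)-TRIP phosphoric acid (5 mol %), toluene, −30 °C; then aqueous work-up
Reagents that add atoms: none
Why: In this chiral phosphoric acid-catalysed allylboration the acid activates 2 by hydrogen bonding to a boronate oxygen, the allyl group is transferred through a closed chair-like six-membered (Zimmerman–Traxler-type) transition state, and the triisopropylphenyl walls of the (R)-catalyst leave the Re face of 1 open, which sets C5 as S before borate 3 is hydrolysed on work-up.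

Step 2
Reactants: 4 (S)-tridec-1-en-4-ol; 5 chlorodiphenylsilane
Product: 6 diphenyl{[(4S)-tridec-1-en-4-yl]oxy}silane
Conditions: Et3N, DMAP (cat.), CH2Cl2, 0 °C to rt; pentane, filtration under argon
Reagents that add atoms: none
Why: O-Silylation of a secondary alcohol with a chlorosilane (substitution at silicon, amine as HCl scavenger) breaks only the O–H bond, so the Si–H bond, the alkene and the C5 centre remain intact.

Step 3
Reactants: 6 diphenyl{[(4S)-tridec-1-en-4-yl]oxy}silane; 7 carbon monoxide
Product: 8 2-[(3S,5S)-5-nonyl-2,2-diphenyl-1,2-oxasilolan-3-yl]acetaldehyde (3,5-cis)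
Conditions: Rh(acac)(CO)2 (2 mol %), CO (ca. 70 bar), benzene, 60 °C, autoclave
Reagents that add atoms: none
Why: The Rh(I) carbonyl species formed from the precatalyst adds oxidatively to the Si–H bond of 6, the tethered alkene inserts into the Rh–Si bond so that silicon binds the internal carbon C3 and rhodium the terminal carbon C2, CO inserts into the C2–Rh bond, and C–H reductive elimination from the acyl rhodium hydride releases the C1 aldehyde and regenerates Rh(I). This is the known rhodium-catalysed intramolecular silylformylation of homoallylic hydrosilyl ethers, and 6 belongs to that substrate class. The one ring formed, the 1,2-oxasilolane O5–Si–C3–C4–C5, closes in the 5-exo-trig mode, because the short O5–C5–C4 tether brings silicon over C3, whereas bonding to C2 would require a 6-endo path. The new C3 centre is controlled by the existing C5 centre: in the envelope-like silylmetalation transition state the nonyl chain lies pseudo-equatorial and the alkene presents the face that places the C2 arm cis to it, which becomes the 3,5-syn relationship after oxidation. The step needs regioselectivity (Si on C3), chemoselectivity (formylation rather than plain hydrosilylation or alkene isomerisation) and 1,3-diastereoselectivity; the tether secures the first, the high CO pressure secures the second by making acyl formation outrun direct C–H elimination, and the C5 substituent secures the third, with any trans isomer to be removed by chromatography of 8.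

Step 4
Reactants: 9 4-bromo-2-methoxyphenol
Product: 10 1-(benzyloxy)-4-bromo-2-methoxybenzene
Conditions: BnBr, K2CO3, DMF, rt
Reagents that add atoms: benzyl bromide, BrCc1ccccc1
Why: Williamson ether synthesis (phenoxide SN2 on a benzylic bromide) masks the acidic phenol with a group that tolerates magnesium, carbanion chemistry and basic peroxide and that leaves in the final hydrogenolysis.

Step 5
Reactants: 8 2-[(3S,5S)-5-nonyl-2,2-diphenyl-1,2-oxasilolan-3-yl]acetaldehyde; 10 1-(benzyloxy)-4-bromo-2-methoxybenzene
Product: 13 1-[4-(benzyloxy)-3-methoxyphenyl]-2-[(3R,5S)-5-nonyl-2,2-diphenyl-1,2-oxasilolan-3-yl]ethan-1-ol (C1 epimers), via aryl Grignard reagent 11 (not isolated), via bromomagnesium alkoxide 12 (not isolated)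
Conditions: 10, Mg, THF, reflux; the solution (1.1 equiv) added to 8, THF, −78 °C; sat. aq. NH4Cl
Reagents that add atoms: none
Why: In this Grignard 1,2-addition the unhindered aliphatic aldehyde should react at −78 °C far faster than the diphenyl-shielded Si–O bond when nearly stoichiometric reagent is run into 8, the new C1 centre needs no control because it is deleted in step 7, and any O5-to-O1 silyl shift in alkoxide 12 is harmless because step 6 removes silicon from either isomer.

Step 6
Reactants: 13 1-[4-(benzyloxy)-3-methoxyphenyl]-2-[(3R,5S)-5-nonyl-2,2-diphenyl-1,2-oxasilolan-3-yl]ethan-1-ol (C1 epimers)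
Product: 14 (3S,5S)-1-[4-(benzyloxy)-3-methoxyphenyl]tetradecane-1,3,5-triol (3,5-syn, C1 epimers)
Conditions: 30 % aq. H2O2 (excess), KF, KHCO3, THF–MeOH 1:1, rt to 40 °C
Reagents that add atoms: hydrogen peroxide, OO
Why: In the Tamao oxidation fluoride and hydroperoxide add to the alkoxysilane silicon and C3 migrates from silicon to oxygen within the hypervalent silyl peroxide with retention, so the cis-oxasilolane gives the syn-3,5-diol, while excess peroxide also oxidises both Si–Ph bonds and the benzyl ether, arene and benzylic alcohol are inert to buffered peroxide.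

Step 7
Reactants: 14 (3S,5S)-1-[4-(benzyloxy)-3-methoxyphenyl]tetradecane-1,3,5-triol (C1 epimers)
Product: 15 (3R,5S)-1-(4-hydroxy-3-methoxyphenyl)tetradecane-3,5-diol
Conditions: H2 (4 bar), Pd(OH)2/C, EtOH–AcOH, rt
Reagents that add atoms: none
Why: Palladium-catalysed hydrogenolysis first cleaves the O-benzyl ether, the liberated para-hydroxy group then makes the secondary benzylic C1–O bond easy to ionise and reduce in the weakly acidic medium, and the non-benzylic C3 and C5 carbinols are not touched, so both C1 epimers converge on one product with both stereocentres intact.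

Compound list
1 | decanal | CCCCCCCCCC=O | starting material
2 | allylboronic acid pinacol ester | C=CCB1OC(C)(C)C(C)(C)O1 | starting material
3 | (S)-tridec-1-en-4-yl pinacol borate | CCCCCCCCC[C@H](OB1OC(C)(C)C(C)(C)O1)CC=C | intermediate
4 | (S)-tridec-1-en-4-ol | CCCCCCCCC[C@H](O)CC=C | intermediate
5 | chlorodiphenylsilane | Cl[SiH](c1ccccc1)c1ccccc1 | starting material
6 | diphenyl{[(4S)-tridec-1-en-4-yl]oxy}silane | CCCCCCCCC[C@H](O[SiH](c1ccccc1)c1ccccc1)CC=C | intermediate
7 | carbon monoxide | [C-]#[O+] | starting material
8 | 2-[(3S,5S)-5-nonyl-2,2-diphenyl-1,2-oxasilolan-3-yl]acetaldehyde (3,5-cis) | CCCCCCCCC[C@H]1C[C@@H](CC=O)[Si](c2ccccc2)(c2ccccc2)O1 | intermediate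
9 | 4-bromo-2-methoxyphenol | COc1cc(Br)ccc1O | starting material
10 | 1-(benzyloxy)-4-bromo-2-methoxybenzene | COc1cc(Br)ccc1OCc1ccccc1 | intermediate
11 | [4-(benzyloxy)-3-methoxyphenyl]magnesium bromide | COc1cc([Mg]Br)ccc1OCc1ccccc1 | intermediate
12 | bromomagnesium alkoxide of 13 (C1 epimers) | CCCCCCCCC[C@H]1C[C@@H](CC(O[Mg]Br)c2ccc(OCc3ccccc3)c(OC)c2)[Si](c2ccccc2)(c2ccccc2)O1 | intermediate
13 | 1-[4-(benzyloxy)-3-methoxyphenyl]-2-[(3R,5S)-5-nonyl-2,2-diphenyl-1,2-oxasilolan-3-yl]ethan-1-ol (C1 epimers) | CCCCCCCCC[C@H]1C[C@@H](CC(O)c2ccc(OCc3ccccc3)c(OC)c2)[Si](c2ccccc2)(c2ccccc2)O1 | intermediate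
14 | (3S,5S)-1-[4-(benzyloxy)-3-methoxyphenyl]tetradecane-1,3,5-triol (3,5-syn, C1 epimers) | CCCCCCCCC[C@H](O)C[C@H](O)CC(O)c1ccc(OCc2ccccc2)c(OC)c1 | intermediate
15 | (3R,5S)-1-(4-hydroxy-3-methoxyphenyl)tetradecane-3,5-diol | CCCCCCCCC[C@H](O)C[C@H](O)CCc1ccc(O)c(OC)c1 | target

Total step count: 7
Longest linear sequence: 6 (steps 1, 2, 3, 5, 6, 7)

Steps most likely to fail

**Step 3.** The unbranched nonyl chain may give too little bias in the cyclisation, which would erode the cis/trans selectivity. Part of the alkyl-rhodium intermediate may also collapse by C–H elimination before it takes up CO, which amounts to plain hydrosilylation. The fallback sets out from 4 and rejoins the route at 15. It replaces kinetic 1,3-induction by thermodynamic control.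
- Cross-metathesis of 4 with N-methoxy-N-methylacrylamide (Hoveyda–Grubbs II catalyst, CH2Cl2, reflux) should give (S,E)-5-hydroxy-N-methoxy-N-methyltetradec-2-enamide F1.
- Benzaldehyde and catalytic KOtBu in THF at 0 °C convert F1, by hemiacetal formation and reversible intramolecular oxa-Michael addition, into the all-equatorial benzylidene acetal all-cis 2-(6-nonyl-2-phenyl-1,3-dioxan-4-yl)-N-methoxy-N-methylacetamide F2. This fixes O3 syn to O5.
- Grignard reagent 11 adds to the Weinreb amide to give the aryl ketone all-cis 1-[4-(benzyloxy)-3-methoxyphenyl]-2-(6-nonyl-2-phenyl-1,3-dioxan-4-yl)ethan-1-one F3.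
- NaBH4 in MeOH reduces F3 to the carbinol all-cis 1-[4-(benzyloxy)-3-methoxyphenyl]-2-(6-nonyl-2-phenyl-1,3-dioxan-4-yl)ethan-1-ol F4.
- The conditions of step 7 then cleave the benzylidene acetal, the benzyl ether and the C1–O bond in one operation to give 15.

**Step 7.** The reduction may stall at the benzylic alcohol once the phenol is free. Alternatively, acid-induced dehydration toward C2 may put the C3 oxygen in an allylic, ionisable position, with loss or scrambling of that centre. The fallback sets out from 14 and rejoins at 15.
- Peracetylation (Ac2O, pyridine, DMAP) should give (3S,5S)-1-[4-(benzyloxy)-3-methoxyphenyl]tetradecane-1,3,5-triyl triacetate F5. Here C1 carries a better leaving group, and O3 and O5 can no longer take part.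
- Neutral hydrogenolysis (H2, Pd/C, EtOAc) removes the benzyl ether and the benzylic acetate to give (3R,5S)-1-(4-hydroxy-3-methoxyphenyl)tetradecane-3,5-diyl diacetate F6.
- Methanolysis (K2CO3, MeOH) then frees 15.

**Step 1.** Facial discrimination may be incomplete with an unbranched aliphatic aldehyde. The wrong enantiomer would then travel to the end, because no later step can remove it. The fallback sets out from 1 and rejoins at 4. It takes the chirality from a kinetic resolution.
- Corey–Chaykovsky epoxidation of 1 (Me3SI, NaH, DMSO–THF) should give racemic 2-nonyloxirane F7.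
- Hydrolytic kinetic resolution with (S,S)-Co(salen)OAc and 0.55 equiv of water consumes the (R)-epoxide and leaves (S)-2-nonyloxirane F8.
- Vinylmagnesium bromide with catalytic CuI in THF at −30 °C opens F8 at the terminal carbon, without touching the stereocentre, to give 4.

Further compounds
F1 | step 3 | (S,E)-5-hydroxy-N-methoxy-N-methyltetradec-2-enamide | CCCCCCCCC[C@H](O)C/C=C/C(=O)N(C)OC
F2 | step 3 | all-cis 2-(6-nonyl-2-phenyl-1,3-dioxan-4-yl)-N-methoxy-N-methylacetamide | CCCCCCCCC[C@H]1C[C@@H](CC(=O)N(C)OC)O[C@@H](c2ccccc2)O1
F3 | step 3 | all-cis 1-[4-(benzyloxy)-3-methoxyphenyl]-2-(6-nonyl-2-phenyl-1,3-dioxan-4-yl)ethan-1-one | CCCCCCCCC[C@H]1C[C@@H](CC(=O)c2ccc(OCc3ccccc3)c(OC)c2)O[C@@H](c2ccccc2)O1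
F4 | step 3 | all-cis 1-[4-(benzyloxy)-3-methoxyphenyl]-2-(6-nonyl-2-phenyl-1,3-dioxan-4-yl)ethan-1-ol (carbinol epimers) | CCCCCCCCC[C@H]1C[C@@H](CC(O)c2ccc(OCc3ccccc3)c(OC)c2)O[C@@H](c2ccccc2)O1
F5 | step 7 | (3S,5S)-1-[4-(benzyloxy)-3-methoxyphenyl]tetradecane-1,3,5-triyl triacetate (C1 epimers) | CCCCCCCCC[C@H](OC(C)=O)C[C@H](OC(C)=O)CC(OC(C)=O)c1ccc(OCc2ccccc2)c(OC)c1
F6 | step 7 | (3R,5S)-1-(4-hydroxy-3-methoxyphenyl)tetradecane-3,5-diyl diacetate | CCCCCCCCC[C@H](OC(C)=O)C[C@H](OC(C)=O)CCc1ccc(O)c(OC)c1
F7 | step 1 | racemic 2-nonyloxirane | CCCCCCCCCC1CO1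
F8 | step 1 | (S)-2-nonyloxirane | CCCCCCCCC[C@H]1CO1
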